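## The problem

Target 21 is a (2S)-flavanone. A phloroglucinol-type ring A is fused to the dihydropyranone ring C; ring B (3-hydroxy-4,5-dimethoxyphenyl) sits on C2, and an (E)-geranyl chain, written below as geranyl for (2E)-3,7-dimethylocta-2,6-dien-1-yl, sits on C6 between the C5 and C7 hydroxyls. C2 is the only stereocentre, so no other centre can control it and its configuration must come from a reagent or catalyst. Because C2 is benzylic, α to O1 and β to the C4 ketone, it is lost by ring opening to the chalcone under base and, more slowly, in hot acid. The chain must be placed at C6 and not at C8, a difference that exists only once ring A is desymmetrised relative to the acyl carbon C4. The two trisubstituted alkenes exclude hydrogenolysis and strong Lewis or Brønsted acids (cyclisation onto an ortho hydroxyl gives chromans). This narrows the choice of protecting groups for the three phenols, while the two methyl ethers must survive. The C3–C4 bond joins a ketone carbon to a methylene, so it can be formed as the C3=C4 alkene of a 4-silyloxy-2H-chromene. That allows ring C to be closed by olefin metathesis between a vinyl group on C2 and a 1-silyloxyvinyl group on C4a, once the O1–C2 ether and its configuration exist.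

## Retrosynthesis

**21 to 19.** No skeletal bond is cut. The C4 ketone is masked as its tert-butyldimethylsilyl enol ether and the three phenols as methoxymethyl ethers, giving chromene 19. Acid returns the ketone (tris-ether 20) and then the phenols. The acetal is chosen because the same groups on ring A serve earlier as directing groups, and one acid treatment then does all the unmasking.

**19 to 18.** The C3=C4 bond is cut, giving diene 18 with ring C open. The neighbouring cuts are weaker: cutting O1–C2 (oxa-Michael closure of a chalcone) places the formation of C2 in a reversible step, and cutting C2–C1' requires a chromone and an aryl metal. The chosen cut leaves C2 inside an ether that is made earlier and is not touched in the ring closure. The forward reaction must engage the two terminal alkenes and ignore the geranyl alkenes.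

**18 to 17.** The O–Si bond of the enol silane is cut, giving methyl ketone 17. Only the methyl side can enolise, so the regiochemistry of the enol ether is not in question.

**17 to 10 and 15.** The O1–C2 bond is cut, giving the ring A phenol 10 and the ring B cinnamyl carbonate 15. This is the convergent point and the place where C2 is set. The forward reaction must put the aryloxide on the aryl-bearing allyl terminus (branched ether) and on one face. A Mitsunobu alternative would need a preformed enantiopure allylic alcohol.

**10 to 7 (through 9 and 8).** The C4a–C4 bond is cut, and within it the methyl–carbonyl bond. Phenol 7 is symmetric: the chain is para to the hydroxyl and the two ortho positions are equivalent, so ortho-formylation can give only aldehyde 8. Methyl addition (9) and oxidation then give 10. The shorter-looking route through geranylated phloroacetophenone is rejected. Partial etherification there would be expected to leave free the hydroxyl crowded between the chain and the acyl group, which leads to the C8 series.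

**7 to 3 and 4 (through 6), and 3 to 1.** The aryl–CH2 bond is cut. In silyl ether 3 the carbon between the two acetal oxygens is the only one activated for lithiation, and coupling with geranyl bromide 4 gives 6; desilylation gives 7. Ether 3 comes from phloroglucinol 1 through bis-acetal 2.

**15 to 11.** The carbonate is cut back through allylic alcohol 14 and cinnamate 13 (C=C bond by Horner–Wadsworth–Emmons olefination) to the protected aldehyde 12 and the commercial aldehyde 11.

## Roads not taken

**Alternative 1:** The cut is C4a–C5, so ring A is built rather than bought.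
- **Key step:** an (S)-2-aryl-2,3-dihydropyran-4-one carrying a methylene-linked 5-geranyl-2,2-dimethyl-1,3-dioxin-4-one, A1, would be heated. It should lose acetone to give an acylketene, whose ketene carbon is attacked by the nucleophilic α-carbon of the vinylogous ester (the future C4a). Enolisation then aromatises ring A and gives A2, the 3'-methoxymethyl ether of the target with both ring A hydroxyls free.
- **Merits:** the chain position is fixed by construction, so the C6/C8 question never arises. Only one protecting group remains at the end.
- **Weak points:** C-acylation of a vinylogous ester carbon by an acylketene is less secure than the usual capture by oxygen nucleophiles. Heating near 110 °C invites ring opening of the dihydropyranone and loss of the C2 configuration. A1 also needs its own enantioselective pyranone synthesis and a geranylated dioxinone.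
- **Comparison:** in regiocontrol and protecting-group economy this road is better. The chosen plan sets against it that every step belongs to a reaction class of established scope and that C2 is fixed before a neutral ring closure.

**Alternative 2:** The cuts are C5–C6, C7–C8 and C4a–C5.
- **Key step:** irradiation of the (S)-6-(diazoacetyl)dihydropyranone A3 with the geranyl-substituted siloxyalkyne A4 would trigger Wolff rearrangement to a vinylketene, ketene–alkyne [2+2] addition, four-electron ring opening and six-electron closure, giving A5 with a free C5 hydroxyl and a silylated C7 hydroxyl.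
- **Merits:** ring A is made regiospecifically in one operation, with its two oxygens already differentiated, from two fragments of similar size.
- **Weak points:** ultraviolet light threatens the E geometry of the chain and the cross-conjugated pyranone. The push–pull vinylketene is a reluctant partner. The diazoketone and an ynol silyl ether with a skipped diene are fragile to make and store. The final electrocyclisation often needs heat that the C2 centre may not tolerate.
- **Comparison:** this road is more convergent on ring A. The chosen plan pays for ring A with a seven-step arene sequence but uses no photochemistry and no high-energy intermediates.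

**Alternative 3:** The cut is C2–C3.
- **Key step:** the achiral diazoketone A6 (a ring A diazomethyl ketone with the ring B benzyl ether ortho to it) would be treated with Rh2(PTTL)4, a divalent rhodium carboxylate, using the enantiomer that gives (S)-A7. The carbenoid at C3 should insert into a benzylic C–H bond next to O1, closing ring C and setting C2 to give A7, the tris(tert-butyldimethylsilyl) ether of the target.
- **Merits:** the stereocentre is made by a catalyst in the ring-forming step from an achiral precursor. The ring B piece is a simple benzyl halide, shorter than carbonate 15.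
- **Weak points:** the carbenoid lies five atoms from the ether oxygen, so oxonium ylide formation and a [1,2]-benzyl shift to a 2-benzylbenzofuran-3-one compete with the six-membered insertion. The geranyl alkenes and the electron-rich ring B are further carbenoid acceptors. Enantioselectivity in such six-ring insertions is less dependable. The diazoketone must come from a doubly ortho-substituted benzoic acid, and the same differentiation of ring A is needed.
- **Comparison:** this road has the shorter ring B fragment and forms the stereocentre during ring closure. The chosen plan sets C2 in a separate, well-understood etherification and closes the ring by a reaction with no competing insertion or ylide path.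

Key step: step 14

Assumption: the (Sa,Sc,Sc) antipode of the binaphthyl phosphoramidite is taken to deliver the aryloxide to the allyl face that gives the (S)-ether, by analogy with unsubstituted cinnamyl carbonates; if the sense proves opposite, the mirror-image ligand is used and nothing else changes.

## Route

Step 1
Reactants: 1 phloroglucinol
Product: 2 3,5-bis(methoxymethoxy)phenol
Conditions: MOMCl (2.0 equiv), i-Pr2NEt, DMF, 0 °C → rt
Reagents that add atoms: chloromethyl methyl ether, COCCl
Why: Williamson-type O-alkylation of the symmetric triol; two equivalents should give the bis-ether as the main component of a statistical mixture, separable from mono- and tris-ether by chromatography.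

Step 2
Reactants: 2 3,5-bis(methoxymethoxy)phenol
Product: 3 [3,5-bis(methoxymethoxy)phenoxy]triisopropylsilane
Conditions: i-Pr3SiCl, imidazole, DMF, rt
Reagents that add atoms: chlorotriisopropylsilane, CC(C)[Si](Cl)(C(C)C)C(C)C
Why: Silylation of the remaining phenol; the bulky silyl ether neither coordinates nor is attacked by an alkyllithium, so the carbon between the two acetal oxygens stays the only activated site.

Step 3
Reactants: 3 [3,5-bis(methoxymethoxy)phenoxy]triisopropylsilane; 4 geranyl bromide
Product: 6 [4-geranyl-3,5-bis(methoxymethoxy)phenoxy]triisopropylsilane, via aryllithium 5 (not isolated)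
Conditions: n-BuLi, THF, 0 °C; CuBr·SMe2 (10 mol %), then 4, −78 °C → rt
Reagents that add atoms: none
Why: Directed ortho-metalation: the C–H flanked by two methoxymethoxy groups is lithiated through cooperative coordination, and copper-catalysed SN2 substitution of the primary allylic bromide forms the aryl–CH2 bond without touching the 2E alkene.

Step 4
Reactants: 6 [4-geranyl-3,5-bis(methoxymethoxy)phenoxy]triisopropylsilane
Product: 7 4-geranyl-3,5-bis(methoxymethoxy)phenol
Conditions: Bu4NF, THF, 0 °C
Reagents that add atoms: none
Why: Fluoride-induced cleavage of the aryl silyl ether; acetals and alkenes are inert, and the phenol obtained is symmetric, so its two ortho positions are equivalent.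

Step 5
Reactants: 7 4-geranyl-3,5-bis(methoxymethoxy)phenol
Product: 8 3-geranyl-6-hydroxy-2,4-bis(methoxymethoxy)benzaldehyde
Conditions: MgCl2, Et3N, (CH2O)n, THF, 65 °C
Reagents that add atoms: paraformaldehyde (as formaldehyde), C=O
Why: Magnesium-mediated ortho-formylation of a phenol: the magnesium aryloxide delivers formaldehyde to the ortho carbon and a second formaldehyde oxidises the hydroxymethyl intermediate by hydride transfer; the para position is blocked and both ortho positions are the same, so only one aldehyde can form.

Step 6
Reactants: 8 3-geranyl-6-hydroxy-2,4-bis(methoxymethoxy)benzaldehyde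
Product: 9 4-geranyl-2-(1-hydroxyethyl)-3,5-bis(methoxymethoxy)phenol (racemic at the carbinol carbon)
Conditions: MeMgBr (3 equiv), THF, 0 °C → rt; aq. NH4Cl
Reagents that add atoms: methylmagnesium bromide, C[Mg]Br
Why: Grignard addition; the first equivalent is consumed by the phenol and the chelated aldehyde then accepts methyl, with a neutral quench to avoid ionising the electron-rich benzylic alcohol. The new carbinol centre is racemic and is removed in step 7.

Step 7
Reactants: 9 4-geranyl-2-(1-hydroxyethyl)-3,5-bis(methoxymethoxy)phenol
Product: 10 1-[3-geranyl-6-hydroxy-2,4-bis(methoxymethoxy)phenyl]ethan-1-one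
Conditions: MnO2 (excess), CH2Cl2, rt
Reagents that add atoms: none
Why: MnO2 oxidises benzylic alcohols selectively and should leave the trisubstituted alkenes, the acetals and the phenol alone; the ketone is stabilised by its hydrogen bond to the ortho hydroxyl.

Step 8
Reactants: 11 3-hydroxy-4,5-dimethoxybenzaldehyde
Product: 12 3,4-dimethoxy-5-(methoxymethoxy)benzaldehyde
Conditions: MOMCl, i-Pr2NEt, CH2Cl2, 0 °C → rt
Reagents that add atoms: chloromethyl methyl ether, COCCl
Why: O-alkylation of the phenol as its methoxymethyl ether, the same acetal as on ring A, so that one final acid treatment frees all three phenols.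

Step 9
Reactants: 12 3,4-dimethoxy-5-(methoxymethoxy)benzaldehyde
Product: 13 ethyl (2E)-3-[3,4-dimethoxy-5-(methoxymethoxy)phenyl]prop-2-enoate
Conditions: (EtO)2P(O)CH2CO2Et, NaH, THF, 0 °C → rt
Reagents that add atoms: triethyl phosphonoacetate, CCOC(=O)CP(=O)(OCC)OCC
Why: Horner–Wadsworth–Emmons olefination; the stabilised phosphonate anion should give the E cinnamate.

Step 10
Reactants: 13 ethyl (2E)-3-[3,4-dimethoxy-5-(methoxymethoxy)phenyl]prop-2-enoate
Product: 14 (2E)-3-[3,4-dimethoxy-5-(methoxymethoxy)phenyl]prop-2-en-1-ol
Conditions: i-Bu2AlH (2.3 equiv), CH2Cl2, −78 °C; Rochelle salt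
Reagents that add atoms: none
Why: 1,2-Reduction of the unsaturated ester by i-Bu2AlH at low temperature gives the allylic alcohol without touching the alkene or the acetal.

Step 11
Reactants: 14 (2E)-3-[3,4-dimethoxy-5-(methoxymethoxy)phenyl]prop-2-en-1-ol
Product: 15 tert-butyl (2E)-3-[3,4-dimethoxy-5-(methoxymethoxy)phenyl]prop-2-en-1-yl carbonate
Conditions: Boc2O, DMAP (10 mol %), CH2Cl2, 0 °C → rt
Reagents that add atoms: di-tert-butyl dicarbonate, CC(C)(C)OC(=O)OC(=O)OC(C)(C)C
Why: DMAP-catalysed acylation of the primary alcohol; the tert-butyl carbonate ionises readily on iridium and releases only tert-butoxide, which does not compete as a nucleophile.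

Step 12
Reactants: 10 1-[3-geranyl-6-hydroxy-2,4-bis(methoxymethoxy)phenyl]ethan-1-one; 15 tert-butyl (2E)-3-[3,4-dimethoxy-5-(methoxymethoxy)phenyl]prop-2-en-1-yl carbonate
Product: 17 1-{6-[(1S)-1-[3,4-dimethoxy-5-(methoxymethoxy)phenyl]prop-2-en-1-yloxy]-3-geranyl-2,4-bis(methoxymethoxy)phenyl}ethan-1-one, via lithium aryloxide 16 (not isolated)
Conditions: LiN(SiMe3)2 (1.0 equiv), THF, 0 °C; then 15, [Ir(cod)Cl]2 (2 mol %), (Sa,Sc,Sc)-(1,1'-binaphthalene-2,2'-diyl) N,N-bis(1-phenylethyl)phosphoramidite (4 mol %, preactivated with n-PrNH2), THF, 50 °C
Reagents that add atoms: none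
Why: Iridium-catalysed enantioselective allylic etherification: the cyclometalated iridium phosphoramidite ionises 15 to a π-allyl complex, which the aryloxide attacks at the aryl-bearing terminus anti to the metal to give the branched ether; the ligand fixes which allyl face is exposed and so sets C2 as S. Preforming the lithium aryloxide with one equivalent of amide leaves the acetyl group untouched.

Step 13
Reactants: 17 the (S)-aryl 1-arylallyl ether methyl ketone
Product: 18 tert-butyl{[1-(2-{[(1S)-1-[3,4-dimethoxy-5-(methoxymethoxy)phenyl]prop-2-en-1-yl]oxy}-5-geranyl-4,6-bis(methoxymethoxy)phenyl)ethenyl]oxy}dimethylsilane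
Conditions: t-BuMe2SiOTf, Et3N, CH2Cl2, −78 → 0 °C
Reagents that add atoms: tert-butyldimethylsilyl trifluoromethanesulfonate, CC(C)(C)[Si](C)(C)OS(=O)(=O)C(F)(F)F
Why: Soft enolisation of the methyl ketone and O-silylation; only the methyl side can enolise, and excess amine with low temperature should keep the silyl triflate from activating the acetals or the allylic ether.

Step 14
Reactants: 18 the (S)-diene with a vinyl group on C2 and a 1-(tert-butyldimethylsilyloxy)vinyl group on C4a
Product: 19 (2S)-4-(tert-butyldimethylsilyloxy)-2-[3,4-dimethoxy-5-(methoxymethoxy)phenyl]-6-geranyl-5,7-bis(methoxymethoxy)-2H-chromene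
Conditions: second-generation Grubbs catalyst RuCl2(H2IMes)(PCy3)(=CHPh) (10 mol %), degassed toluene (0.005 M), 70 °C
Reagents that add atoms: none
Why: Ring-closing olefin metathesis: the ruthenium benzylidene should exchange first with the monosubstituted vinyl group on C2, the only unhindered alkene, to give an alkylidene at the future C3; this adds across the 1,1-disubstituted silyloxyvinyl group on C4a in a [2+2] step, and cycloreversion of the ruthenacyclobutane forms the C3=C4 bond, returns Ru=CH2 and sets ethene free. The closest known reaction type is the enol silane–ene ring-closing metathesis that gives cyclic silyl enol ethers, including 4-silyloxy-1,2-dihydroquinolines from N-allyl anilines with the same 1-silyloxyvinyl group, together with the closure of ortho-vinyl aryl allyl ethers to 2H-chromenes. Ring C closes as a six-membered ring with an endocyclic double bond, the favoured size for this reaction, and the two reacting groups are held ortho to each other on ring A. No stereocentre is formed; C2 keeps the configuration set in step 12 because no bond to it is made or broken and the medium is neutral. The step needs selectivity for the two terminal alkenes over the two trisubstituted geranyl alkenes, which their substitution and the position of the chain para to O1 secure, and for ring closure over dimerisation, which high dilution secures. Degassed solvent and a short reaction time limit ruthenium hydride formation and migration of the C2 vinyl double bond.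

Step 15
Reactants: 19 the (2S)-4-silyloxy-2H-chromene
Product: 21 (2S)-5,7-dihydroxy-2-(3-hydroxy-4,5-dimethoxyphenyl)-6-geranyl-2,3-dihydro-4H-chromen-4-one (CNP0228243.1), via tris(methoxymethyl) flavanone 20 (not isolated)
Conditions: 3 M aq. HCl, MeOH, 50 °C
Reagents that add atoms: none
Why: Acid first protonates the enol silane at C3 to give the C4 ketone 20 and then cleaves the three acetals by oxocarbenium loss to methanol; no bond to C2 is involved, and the moderate temperature should limit chalcone-type ring opening and cyclisation of the geranyl chain.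

## Compound list

1 | phloroglucinol (benzene-1,3,5-triol) | Oc1cc(O)cc(O)c1 | starting material
2 | 3,5-bis(methoxymethoxy)phenol | COCOc1cc(O)cc(OCOC)c1 | intermediate
3 | [3,5-bis(methoxymethoxy)phenoxy]triisopropylsilane | COCOc1cc(O[Si](C(C)C)(C(C)C)C(C)C)cc(OCOC)c1 | intermediate
4 | geranyl bromide, (2E)-1-bromo-3,7-dimethylocta-2,6-diene | CC(C)=CCC/C(C)=C/CBr | starting material
5 | [2,6-bis(methoxymethoxy)-4-(triisopropylsilyloxy)phenyl]lithium | [Li]c1c(OCOC)cc(O[Si](C(C)C)(C(C)C)C(C)C)cc1OCOC | intermediate
6 | {4-[(2E)-3,7-dimethylocta-2,6-dien-1-yl]-3,5-bis(methoxymethoxy)phenoxy}triisopropylsilane | CC(C)=CCC/C(C)=C/Cc1c(OCOC)cc(O[Si](C(C)C)(C(C)C)C(C)C)cc1OCOC | intermediate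
7 | 4-[(2E)-3,7-dimethylocta-2,6-dien-1-yl]-3,5-bis(methoxymethoxy)phenol | CC(C)=CCC/C(C)=C/Cc1c(OCOC)cc(O)cc1OCOC | intermediate
8 | 3-[(2E)-3,7-dimethylocta-2,6-dien-1-yl]-6-hydroxy-2,4-bis(methoxymethoxy)benzaldehyde | CC(C)=CCC/C(C)=C/Cc1c(OCOC)cc(O)c(C=O)c1OCOC | intermediate
9 | 4-[(2E)-3,7-dimethylocta-2,6-dien-1-yl]-2-(1-hydroxyethyl)-3,5-bis(methoxymethoxy)phenol, racemic | CC(C)=CCC/C(C)=C/Cc1c(OCOC)cc(O)c(C(C)O)c1OCOC | intermediate
10 | 1-{3-[(2E)-3,7-dimethylocta-2,6-dien-1-yl]-6-hydroxy-2,4-bis(methoxymethoxy)phenyl}ethan-1-one | CC(C)=CCC/C(C)=C/Cc1c(OCOC)cc(O)c(C(C)=O)c1OCOC | intermediate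
11 | 3-hydroxy-4,5-dimethoxybenzaldehyde | COc1cc(C=O)cc(O)c1OC | starting material
12 | 3,4-dimethoxy-5-(methoxymethoxy)benzaldehyde | COCOc1cc(C=O)cc(OC)c1OC | intermediate
13 | ethyl (2E)-3-[3,4-dimethoxy-5-(methoxymethoxy)phenyl]prop-2-enoate | CCOC(=O)/C=C/c1cc(OC)c(OC)c(OCOC)c1 | intermediate
14 | (2E)-3-[3,4-dimethoxy-5-(methoxymethoxy)phenyl]prop-2-en-1-ol | OC/C=C/c1cc(OC)c(OC)c(OCOC)c1 | intermediate
15 | tert-butyl (2E)-3-[3,4-dimethoxy-5-(methoxymethoxy)phenyl]prop-2-en-1-yl carbonate | CC(C)(C)OC(=O)OC/C=C/c1cc(OC)c(OC)c(OCOC)c1 | intermediate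
16 | lithium 2-acetyl-4-[(2E)-3,7-dimethylocta-2,6-dien-1-yl]-3,5-bis(methoxymethoxy)phenolate | [Li+].[O-]c1cc(OCOC)c(C/C=C(\C)CCC=C(C)C)c(OCOC)c1C(C)=O | intermediate
17 | 1-{6-[(1S)-1-[3,4-dimethoxy-5-(methoxymethoxy)phenyl]prop-2-en-1-yloxy]-3-[(2E)-3,7-dimethylocta-2,6-dien-1-yl]-2,4-bis(methoxymethoxy)phenyl}ethan-1-one | COc1cc([C@@H](Oc2cc(OCOC)c(C/C=C(\C)CCC=C(C)C)c(OCOC)c2C(C)=O)C=C)cc(OCOC)c1OC | intermediate
18 | tert-butyl{[1-(2-{[(1S)-1-[3,4-dimethoxy-5-(methoxymethoxy)phenyl]prop-2-en-1-yl]oxy}-5-[(2E)-3,7-dimethylocta-2,6-dien-1-yl]-4,6-bis(methoxymethoxy)phenyl)ethenyl]oxy}dimethylsilane | COc1cc([C@@H](Oc2cc(OCOC)c(C/C=C(\C)CCC=C(C)C)c(OCOC)c2C(=C)O[Si](C)(C)C(C)(C)C)C=C)cc(OCOC)c1OC | intermediate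
19 | (2S)-4-(tert-butyldimethylsilyloxy)-2-[3,4-dimethoxy-5-(methoxymethoxy)phenyl]-6-[(2E)-3,7-dimethylocta-2,6-dien-1-yl]-5,7-bis(methoxymethoxy)-2H-chromene | COc1cc([C@@H]2C=C(O[Si](C)(C)C(C)(C)C)c3c(cc(OCOC)c(C/C=C(\C)CCC=C(C)C)c3OCOC)O2)cc(OCOC)c1OC | intermediate
20 | (2S)-2-[3,4-dimethoxy-5-(methoxymethoxy)phenyl]-6-[(2E)-3,7-dimethylocta-2,6-dien-1-yl]-5,7-bis(methoxymethoxy)-2,3-dihydro-4H-chromen-4-one | COc1cc([C@@H]2CC(=O)c3c(cc(OCOC)c(C/C=C(\C)CCC=C(C)C)c3OCOC)O2)cc(OCOC)c1OC | intermediate
21 | (2S)-5,7-dihydroxy-2-(3-hydroxy-4,5-dimethoxyphenyl)-6-[(2E)-3,7-dimethylocta-2,6-dien-1-yl]-2,3-dihydro-4H-chromen-4-one | COc1cc([C@@H]2CC(=O)c3c(cc(O)c(C/C=C(\C)CCC=C(C)C)c3O)O2)cc(O)c1OC | target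

## Step count and least certain steps

Total: 15 steps. Longest linear sequence: 11 steps (steps 1–7, then 12–15); the ring B branch is steps 8–11.

**Step 14 (key step).** The hindered 1,1-disubstituted enol silane, flanked by two ortho oxygen substituents, may engage the ruthenium alkylidene too slowly. The catalyst could then decay to hydride species that migrate the C2 vinyl double bond, or the vinyl groups could dimerise. Fallback: set out from 10 and 12. Claisen–Schmidt condensation (KOH, EtOH) should give (2E)-1-[3-geranyl-6-hydroxy-2,4-bis(methoxymethoxy)phenyl]-3-[3,4-dimethoxy-5-(methoxymethoxy)phenyl]prop-2-en-1-one F1. Intramolecular oxa-Michael addition under a cinchona-derived bifunctional thiourea (pseudoenantiomer giving the 2S flavanone) closes ring C, the (S)-enantiomer being secured if necessary by chromatography on a chiral stationary phase. This path has weaker stereocontrol than the main route and returns at 20, which is then deprotected as in step 15.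

**Step 12.** The chelated ortho-acyl aryloxide is a weak nucleophile, so attack on the allyl complex may be slow. The electron-rich branched ether may also re-ionise on iridium, which would erode the branched-to-linear ratio and the enantiomeric purity. Fallback: set out from 12. Addition of vinylmagnesium bromide gives racemic 1-[3,4-dimethoxy-5-(methoxymethoxy)phenyl]prop-2-en-1-ol F2. Sharpless kinetic resolution (Ti(Oi-Pr)4, t-BuOOH, with the diisopropyl tartrate antipode chosen to leave the R carbinol) gives (1R)-1-[3,4-dimethoxy-5-(methoxymethoxy)phenyl]prop-2-en-1-ol F3. Mitsunobu etherification of F3 with phenol 10 (PPh3, diisopropyl azodicarboxylate) proceeds with inversion and returns at 17.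

**Step 6 (with step 7).** The very electron-rich ortho-hydroxybenzyl alcohol 9 may dehydrate to an ortho-quinone methide during work-up or on MnO2 and then oligomerise. Fallback: set out from 8 and 15 and cap the phenol first. The lithium aryloxide of 8 is etherified under the conditions of step 12 to give 6-[(1S)-1-[3,4-dimethoxy-5-(methoxymethoxy)phenyl]prop-2-en-1-yloxy]-3-geranyl-2,4-bis(methoxymethoxy)benzaldehyde F4. MeMgBr addition gives the secondary alcohol 1-{6-[(1S)-1-arylprop-2-en-1-yloxy]-3-geranyl-2,4-bis(methoxymethoxy)phenyl}ethan-1-ol F5 as a mixture of carbinol epimers. Dess–Martin periodinane oxidation returns at 17.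

**Step 15.** Once the C5 and C7 phenols are free, protic acid may add them across the proximal geranyl alkene (chroman formation). Prolonged heating may also open and reclose ring C, with loss of configuration at C2. Fallback: set out from 19 and release the groups in two stages without aqueous mineral acid. Bu4NF buffered with AcOH (THF, 0 °C) converts the enol silane into ketone 20, which is isolated. ZnBr2 with n-PrSH (CH2Cl2, 0 °C, minutes) then removes the three acetals by thiol capture of the methoxymethyl cation and returns at 21.

## Further compounds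

F1 | step 14 | (2E)-1-{3-[(2E)-3,7-dimethylocta-2,6-dien-1-yl]-6-hydroxy-2,4-bis(methoxymethoxy)phenyl}-3-[3,4-dimethoxy-5-(methoxymethoxy)phenyl]prop-2-en-1-one | COc1cc(/C=C/C(=O)c2c(O)cc(OCOC)c(C/C=C(\C)CCC=C(C)C)c2OCOC)cc(OCOC)c1OC
F2 | step 12 | 1-[3,4-dimethoxy-5-(methoxymethoxy)phenyl]prop-2-en-1-ol, racemic | COc1cc(C(O)C=C)cc(OCOC)c1OC
F3 | step 12 | (1R)-1-[3,4-dimethoxy-5-(methoxymethoxy)phenyl]prop-2-en-1-ol | COc1cc([C@H](O)C=C)cc(OCOC)c1OC
F4 | step 6 | 6-[(1S)-1-[3,4-dimethoxy-5-(methoxymethoxy)phenyl]prop-2-en-1-yloxy]-3-[(2E)-3,7-dimethylocta-2,6-dien-1-yl]-2,4-bis(methoxymethoxy)benzaldehyde | COc1cc([C@@H](Oc2cc(OCOC)c(C/C=C(\C)CCC=C(C)C)c(OCOC)c2C=O)C=C)cc(OCOC)c1OC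
F5 | step 6 | 1-{6-[(1S)-1-[3,4-dimethoxy-5-(methoxymethoxy)phenyl]prop-2-en-1-yloxy]-3-[(2E)-3,7-dimethylocta-2,6-dien-1-yl]-2,4-bis(methoxymethoxy)phenyl}ethan-1-ol, mixture of carbinol epimers | COc1cc([C@@H](Oc2cc(OCOC)c(C/C=C(\C)CCC=C(C)C)c(OCOC)c2C(C)O)C=C)cc(OCOC)c1OC
F0 | step 15 | none | none
A1 | alternative 1 | (2S)-2-[3,4-dimethoxy-5-(methoxymethoxy)phenyl]-6-({5-[(2E)-3,7-dimethylocta-2,6-dien-1-yl]-2,2-dimethyl-4-oxo-4H-1,3-dioxin-6-yl}methyl)-2,3-dihydro-4H-pyran-4-one | COc1cc([C@@H]2CC(=O)C=C(CC3=C(C/C=C(\C)CCC=C(C)C)C(=O)OC(C)(C)O3)O2)cc(OCOC)c1OC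
A2 | alternative 1 | (2S)-6-geranyl-5,7-dihydroxy-2-[3,4-dimethoxy-5-(methoxymethoxy)phenyl]-2,3-dihydro-4H-chromen-4-one | COc1cc([C@@H]2CC(=O)c3c(cc(O)c(C/C=C(\C)CCC=C(C)C)c3O)O2)cc(OCOC)c1OC
A3 | alternative 2 | (2S)-6-(diazoacetyl)-2-[3,4-dimethoxy-5-(methoxymethoxy)phenyl]-2,3-dihydro-4H-pyran-4-one | COc1cc([C@@H]2CC(=O)C=C(C(=O)C=[N+]=[N-])O2)cc(OCOC)c1OC
A4 | alternative 2 | {[(4E)-5,9-dimethyldeca-4,8-dien-1-yn-1-yl]oxy}triisopropylsilane | CC(C)=CCC/C(C)=C/CC#CO[Si](C(C)C)(C(C)C)C(C)C
A5 | alternative 2 | (2S)-6-geranyl-5-hydroxy-2-[3,4-dimethoxy-5-(methoxymethoxy)phenyl]-7-(triisopropylsilyloxy)-2,3-dihydro-4H-chromen-4-one | COc1cc([C@@H]2CC(=O)c3c(cc(O[Si](C(C)C)(C(C)C)C(C)C)c(C/C=C(\C)CCC=C(C)C)c3O)O2)cc(OCOC)c1OC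
A6 | alternative 3 | 2-diazo-1-{6-[3-(tert-butyldimethylsilyloxy)-4,5-dimethoxybenzyloxy]-3-geranyl-2,4-bis(tert-butyldimethylsilyloxy)phenyl}ethan-1-one | COc1cc(COc2cc(O[Si](C)(C)C(C)(C)C)c(C/C=C(\C)CCC=C(C)C)c(O[Si](C)(C)C(C)(C)C)c2C(=O)C=[N+]=[N-])cc(O[Si](C)(C)C(C)(C)C)c1OC
A7 | alternative 3 | (2S)-2-[3-(tert-butyldimethylsilyloxy)-4,5-dimethoxyphenyl]-6-geranyl-5,7-bis(tert-butyldimethylsilyloxy)-2,3-dihydro-4H-chromen-4-one | COc1cc([C@@H]2CC(=O)c3c(cc(O[Si](C)(C)C(C)(C)C)c(C/C=C(\C)CCC=C(C)C)c3O[Si](C)(C)C(C)(C)C)O2)cc(O[Si](C)(C)C(C)(C)C)c1OC
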